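**Synthetic plan**
1. Cuts, in retrosynthetic order: C3–Br and C2–OH (hydroxybromination of a cyclic enol ether); O1–C2 (hemiketal of a δ-hydroxy ketone); the vinylic C–Br bond (from a vinylsilane); the C5–C(Cl) bond ([3,3] shift of an ester enolate); the ester C–O bond.
2. Enabling feature: ring carbon C5 (the CH between C4H2 and the O-bound C6H2) carries the exocyclic quaternary C(CH3)(Cl) with its (E)-2-bromovinyl group. Read with C6 as a carboxyl carbon, C6–C5–C(Cl)–CH=CH is a γ,δ-unsaturated acid.
3. Forward: an α-silyl chloroallylic alcohol (from but-2-yn-1-ol) and a ketal acid (from 5-oxohexanoic acid) are joined as an ester, and the Claisen shift makes the C–C bond on the open chain. The oxane, the only ring, is closed late by the C6 hydroxyl adding to the C2 ketone, then dehydrated and hydroxybrominated.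
4. Stereochemistry: one carbinol centre, set by asymmetric transfer hydrogenation, is relayed through a chair transition state to C5 and to the chlorinated carbon. C3 and C2 are set by equilibration.

Key step: step 8

Assumption: the facial sense of step 3 is taken from alkynyl methyl ketones, with SiMe3 in the place of methyl; should the S alcohol form, the (S,S) catalyst would be used.
Remark: hydroxy ketone 19 and the α-bromo ketone behind 22 and 23 are in ring–chain equilibrium with their six-membered hemiketals; each is drawn in the form named.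

**Step 1**
Reactants: 1 but-2-yn-1-ol
Product: 3 rac-1-(trimethylsilyl)but-2-yn-1-ol, via trimethyl(but-2-yn-1-yloxy)silane 2 (not isolated)
Conditions: n-BuLi, THF, −78 °C; Me3SiCl, −78 to 0 °C; t-BuLi, −78 to −40 °C; AcOH, −78 °C
Reagents that add atoms: chlorotrimethylsilane, C[Si](C)(C)Cl
Why: O-silylation followed by lithiation of the propargylic O–CH2 position sets off a [1,2] retro-Brook (O to C) silyl shift driven by the O–Li pairing, a standard entry to α-silyl propargylic alcohols; the product is racemic and the cold acidic quench prevents the reverse shift.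

**Step 2**
Reactants: 3 rac-1-(trimethylsilyl)but-2-yn-1-ol
Product: 4 1-(trimethylsilyl)but-2-yn-1-one
Conditions: (COCl)2, DMSO, CH2Cl2, −78 °C; Et3N, −78 to 0 °C
Reagents that add atoms: none
Why: Swern oxidation is the usual way from α-hydroxysilanes to acylsilanes and leaves the internal alkyne alone; the volatile, light-sensitive acylsilane would be carried on in solution.

**Step 3**
Reactants: 4 1-(trimethylsilyl)but-2-yn-1-one
Product: 5 (R)-1-(trimethylsilyl)but-2-yn-1-ol
Conditions: Ru[(R,R)-TsDPEN](p-cymene) (base-free amido complex, 1 mol%), i-PrOH, rt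
Reagents that add atoms: none
Why: Noyori asymmetric transfer hydrogenation reduces alkynyl ketones through a six-membered Ru–H/N–H transition state with the alkynyl group next to the arene ligand and the bulky SiMe3 away from it, so the (R,R) catalyst should give the R carbinol, the only reagent-controlled stereocentre of the route.

**Step 4**
Reactants: 5 (R)-1-(trimethylsilyl)but-2-yn-1-ol
Product: 7 (1R,2Z)-3-chloro-1-(trimethylsilyl)but-2-en-1-ol, via cyclic vinylalanate 6 (not isolated)
Conditions: NaAlH2(OCH2CH2OCH3)2, THF, 0 °C to rt; NCS, −78 to 0 °C; aq. KNaC4H4O6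
Reagents that add atoms: N-chlorosuccinimide, O=C1CCC(=O)N1Cl
Why: Alkoxide-directed anti hydroalumination puts hydride on C2 and aluminium on C3 in a five-membered alanate, and chlorinolysis of the C–Al bond with retention leaves chlorine cis to the carbinol carbon, a known route to (Z)-3-haloallylic alcohols; the carbinol centre is untouched and the aluminium-bound alkoxide should not undergo Brook rearrangement.

**Step 5**
Reactants: 8 5-oxohexanoic acid
Product: 9 2-hydroxyethyl 4-(2-methyl-1,3-dioxolan-2-yl)butanoate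
Conditions: HOCH2CH2OH (5 equiv), TsOH·H2O (cat.), toluene, reflux, Dean–Stark
Reagents that add atoms: ethylene glycol, OCCO
Why: Acid-catalysed ketalisation with azeotropic removal of water protects the ketone against the later amide base; the concurrent Fischer esterification is harmless because the ester is cleaved in the next step.

**Step 6**
Reactants: 9 2-hydroxyethyl 4-(2-methyl-1,3-dioxolan-2-yl)butanoate
Product: 10 4-(2-methyl-1,3-dioxolan-2-yl)butanoic acid
Conditions: NaOH, MeOH/H2O, rt; then 1 M HCl to pH 4, 0 °C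
Reagents that add atoms: sodium hydroxide, [Na+].[OH-]
Why: Saponification frees the carboxylic acid while the dioxolane, stable to base and to a brief cold acidification, stays in place.

**Step 7**
Reactants: 7 (1R,2Z)-3-chloro-1-(trimethylsilyl)but-2-en-1-ol and 10 4-(2-methyl-1,3-dioxolan-2-yl)butanoic acid
Product: 11 (1R,2Z)-3-chloro-1-(trimethylsilyl)but-2-en-1-yl 4-(2-methyl-1,3-dioxolan-2-yl)butanoate
Conditions: DCC, DMAP (cat.), CH2Cl2, 0 °C to rt
Reagents that add atoms: none
Why: Steglich esterification acylates the hindered α-silyl carbinol at oxygen under neutral conditions, so the carbinol configuration, the Z vinyl chloride and the ketal are retained and no Brook shift is provoked.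

**Step 8**
Reactants: 11 (1R,2Z)-3-chloro-1-(trimethylsilyl)but-2-en-1-yl 4-(2-methyl-1,3-dioxolan-2-yl)butanoate
Product: 15 (2R,3S,4E)-3-chloro-3-methyl-2-[2-(2-methyl-1,3-dioxolan-2-yl)ethyl]-5-(trimethylsilyl)pent-4-enoic acid, via lithium enolate 12 (not isolated), via silyl ketene acetal 13 (not isolated), via trimethylsilyl ester 14 (not isolated)
Conditions: LiN(i-Pr)2, THF, −78 °C; Me3SiCl/Et3N, −78 °C to rt (to 40 °C if the shift is slow); H2O, then aq. NaH2PO4
Reagents that add atoms: none
Why: Proposed new method: an Ireland–Claisen rearrangement has not been run with chlorine on the bond-forming alkene carbon, but kinetic enolisation, O-silylation and a concerted suprafacial [3,3] shift of ketene acetal 13 should apply unchanged, because the vinylic C–Cl bond lies orthogonal to the reacting π system and becomes a tertiary allylic chloride only once the new bond exists, under cold, non-ionising conditions in which it should persist. The closest known reactions are the ester-enolate Claisen rearrangement of α-silyl allylic esters, which gives (E)-vinylsilanes with 1,3-chirality transfer, and the aromatic Claisen rearrangement of 3-chlorobut-2-enyl aryl ethers, which shows that a chlorinated terminus accepts the new C–C bond. The step forms the C2–C3 bond of 15 (C5–C(Cl) of the target) and closes no ring. Both new stereocentres come from the R carbinol carbon of 11 through a chair transition state: SiMe3 equatorial (hence the E vinylsilane), the Z chlorine axial and the methyl equatorial at the chlorinated terminus (hence 3S), and the ketene acetal side chain, cis to the allylic oxygen, axial (hence 2R). The step needs one enolate geometry, one vinyl chloride geometry and chair over boat; these are secured by LiN(i-Pr)2 in THF without polar cosolvent (α-H syn to OLi), by the anti hydroalumination of step 4, and by the bulk of SiMe3, which has no acceptable axial position.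

**Step 9**
Reactants: 15 (2R,3S,4E)-3-chloro-3-methyl-2-[2-(2-methyl-1,3-dioxolan-2-yl)ethyl]-5-(trimethylsilyl)pent-4-enoic acid
Product: 16 methyl (2R,3S,4E)-3-chloro-3-methyl-2-[2-(2-methyl-1,3-dioxolan-2-yl)ethyl]-5-(trimethylsilyl)pent-4-enoate
Conditions: Me3SiCHN2, toluene/MeOH (4:1), 0 °C
Reagents that add atoms: (trimethylsilyl)diazomethane, C[Si](C)(C)C=[N+]=[N-]
Why: Diazoalkane O-methylation is neutral, so neither the stereocentre α to the carboxyl nor the β-chloride (prone to base-induced loss of HCl) is endangered, and the ester blocks halolactonisation in the next step.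

**Step 10**
Reactants: 16 methyl (2R,3S,4E)-3-chloro-3-methyl-2-[2-(2-methyl-1,3-dioxolan-2-yl)ethyl]-5-(trimethylsilyl)pent-4-enoate
Product: 17 methyl (2R,3S,4E)-5-bromo-3-chloro-3-methyl-2-[2-(2-methyl-1,3-dioxolan-2-yl)ethyl]pent-4-enoate
Conditions: NBS, MeCN, 0 °C to rt, dark
Reagents that add atoms: N-bromosuccinimide, O=C1CCC(=O)N1Br
Why: In this electrophilic ipso-bromodesilylation Br+ adds to the silicon-bearing carbon and the β-silyl cation loses SiMe3 after the least-motion rotation, so the E geometry should be retained as known for (E)-vinyltrimethylsilanes with NBS in acetonitrile; ester, ketal and tertiary chloride are inert to NBS.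

**Step 11**
Reactants: 17 methyl (2R,3S,4E)-5-bromo-3-chloro-3-methyl-2-[2-(2-methyl-1,3-dioxolan-2-yl)ethyl]pent-4-enoate
Product: 18 (2R,3S,4E)-5-bromo-3-chloro-3-methyl-2-[2-(2-methyl-1,3-dioxolan-2-yl)ethyl]pent-4-en-1-ol
Conditions: i-Bu2AlH (2.5 equiv), CH2Cl2, −78 °C; aq. KNaC4H4O6
Reagents that add atoms: none
Why: i-Bu2AlH reduces the methyl ester to the primary alcohol (the future C6–OH) at low temperature without touching the vinyl bromide, the tertiary allylic chloride or the ketal, and without base that could epimerise C2.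

**Step 12**
Reactants: 18 (2R,3S,4E)-5-bromo-3-chloro-3-methyl-2-[2-(2-methyl-1,3-dioxolan-2-yl)ethyl]pent-4-en-1-ol
Product: 19 (5R,6S,7E)-8-bromo-6-chloro-5-(hydroxymethyl)-6-methyloct-7-en-2-one
Conditions: 1 M aq. HCl, THF, rt
Reagents that add atoms: water, O
Why: Mild aqueous acid hydrolyses the dioxolane to the methyl ketone, and room temperature with short contact should keep the tertiary allylic chloride from ionising.

**Step 13**
Reactants: 19 (5R,6S,7E)-8-bromo-6-chloro-5-(hydroxymethyl)-6-methyloct-7-en-2-one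
Product: 21 (3R)-3-[(2S,3E)-4-bromo-2-chlorobut-3-en-2-yl]-6-methyl-3,4-dihydro-2H-pyran, via cyclic hemiketal 20 (not isolated)
Conditions: PPTS (cat.), toluene, 4 Å molecular sieves, 80 °C
Reagents that add atoms: none
Why: The C6 hydroxyl adds to the C2 carbonyl (6-exo-trig) to close the oxane ring as hemiketal 20, and acid-catalysed loss of water over sieves gives the thermodynamically preferred endocyclic, trisubstituted enol ether, a standard cyclodehydration of δ-hydroxy ketones.

**Step 14**
Reactants: 21 (3R)-3-[(2S,3E)-4-bromo-2-chlorobut-3-en-2-yl]-6-methyl-3,4-dihydro-2H-pyran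
Product: 22 (5R)-3-bromo-5-[(2S,3E)-4-bromo-2-chlorobut-3-en-2-yl]-2-methyloxan-2-ol as a mixture of C3 epimers
Conditions: NBS, THF/H2O (4:1), 0 °C
Reagents that add atoms: N-bromosuccinimide, O=C1CCC(=O)N1Br; water, O
Why: Br+ attacks the electron-rich enol ether at C3 (not the methyl group and not the electron-poor bromovinyl alkene) and water captures the oxocarbenium ion at C2, the usual hydroxybromination of enol ethers; axial attack is expected to favour the C3 epimer with axial bromine, so 22 is taken on as a mixture.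

**Step 15**
Reactants: 22 (5R)-3-bromo-5-[(2S,3E)-4-bromo-2-chlorobut-3-en-2-yl]-2-methyloxan-2-ol (C3 epimers)
Product: 23 (2R,3S,5R)-3-bromo-5-[(2S,3E)-4-bromo-2-chlorobut-3-en-2-yl]-2-methyloxan-2-ol (target)
Conditions: LiBr, THF/H2O (20:1), rt
Reagents that add atoms: lithium bromide, [Li+].[Br-] (its bromide exchanges with the bromine at C3)
Why: In the ring-opened α-bromo ketone, bromide displaces bromide at C3 by SN2 (the known halide-exchange epimerisation of α-bromo carbonyl compounds), so the C3 epimers interconvert and the mixture should settle on the hemiketal with bromine, methyl and side chain equatorial and the anomeric hydroxyl axial, which fixes C3 (S) and C2 (R) under thermodynamic control.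

**Compound list**
1 | but-2-yn-1-ol | CC#CCO | starting material
2 | trimethyl(but-2-yn-1-yloxy)silane | CC#CCO[Si](C)(C)C | intermediate
3 | rac-1-(trimethylsilyl)but-2-yn-1-ol | CC#CC(O)[Si](C)(C)C | intermediate
4 | 1-(trimethylsilyl)but-2-yn-1-one | CC#CC(=O)[Si](C)(C)C | intermediate
5 | (R)-1-(trimethylsilyl)but-2-yn-1-ol | C[Si](C)(C)[C@@H](O)C#CC | intermediate
6 | sodium cyclic vinylalanate of 5 (five-membered O–Al–C(CH3)=CH–CH(SiMe3) ring, two 2-methoxyethoxy groups on Al) | C[Si](C)(C)[C@H]1O[Al-](OCCOC)(OCCOC)C(C)=C1.[Na+] | intermediate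
7 | (1R,2Z)-3-chloro-1-(trimethylsilyl)but-2-en-1-ol | C[Si](C)(C)[C@@H](O)/C=C(\Cl)C | intermediate
8 | 5-oxohexanoic acid | CC(=O)CCCC(=O)O | starting material
9 | 2-hydroxyethyl 4-(2-methyl-1,3-dioxolan-2-yl)butanoate | CC1(CCCC(=O)OCCO)OCCO1 | intermediate
10 | 4-(2-methyl-1,3-dioxolan-2-yl)butanoic acid | CC1(CCCC(=O)O)OCCO1 | intermediate
11 | (1R,2Z)-3-chloro-1-(trimethylsilyl)but-2-en-1-yl 4-(2-methyl-1,3-dioxolan-2-yl)butanoate | CC1(CCCC(=O)O[C@@H](/C=C(\Cl)C)[Si](C)(C)C)OCCO1 | intermediate
12 | lithium enolate of 11, α-hydrogen syn to OLi (side chain cis to the allylic oxygen) | [Li+].[O-]/C(=C/CCC1(C)OCCO1)O[C@@H](/C=C(\Cl)C)[Si](C)(C)C | intermediate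
13 | trimethylsilyl ketene acetal of 11, E (side chain trans to OSiMe3) | C[Si](C)(C)O/C(=C/CCC1(C)OCCO1)O[C@@H](/C=C(\Cl)C)[Si](C)(C)C | intermediate
14 | trimethylsilyl (2R,3S,4E)-3-chloro-3-methyl-2-[2-(2-methyl-1,3-dioxolan-2-yl)ethyl]-5-(trimethylsilyl)pent-4-enoate | C[C@@](Cl)(/C=C/[Si](C)(C)C)[C@H](CCC1(C)OCCO1)C(=O)O[Si](C)(C)C | intermediate
15 | (2R,3S,4E)-3-chloro-3-methyl-2-[2-(2-methyl-1,3-dioxolan-2-yl)ethyl]-5-(trimethylsilyl)pent-4-enoic acid | C[C@@](Cl)(/C=C/[Si](C)(C)C)[C@H](CCC1(C)OCCO1)C(=O)O | intermediate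
16 | methyl (2R,3S,4E)-3-chloro-3-methyl-2-[2-(2-methyl-1,3-dioxolan-2-yl)ethyl]-5-(trimethylsilyl)pent-4-enoate | C[C@@](Cl)(/C=C/[Si](C)(C)C)[C@H](CCC1(C)OCCO1)C(=O)OC | intermediate
17 | methyl (2R,3S,4E)-5-bromo-3-chloro-3-methyl-2-[2-(2-methyl-1,3-dioxolan-2-yl)ethyl]pent-4-enoate | C[C@@](Cl)(/C=C/Br)[C@H](CCC1(C)OCCO1)C(=O)OC | intermediate
18 | (2R,3S,4E)-5-bromo-3-chloro-3-methyl-2-[2-(2-methyl-1,3-dioxolan-2-yl)ethyl]pent-4-en-1-ol | C[C@@](Cl)(/C=C/Br)[C@H](CCC1(C)OCCO1)CO | intermediate
19 | (5R,6S,7E)-8-bromo-6-chloro-5-(hydroxymethyl)-6-methyloct-7-en-2-one | C[C@@](Cl)(/C=C/Br)[C@H](CCC(C)=O)CO | intermediate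
20 | (5R)-5-[(2S,3E)-4-bromo-2-chlorobut-3-en-2-yl]-2-methyloxan-2-ol (both anomers) | C[C@@](Cl)(/C=C/Br)[C@H]1COC(C)(O)CC1 | intermediate
21 | (3R)-3-[(2S,3E)-4-bromo-2-chlorobut-3-en-2-yl]-6-methyl-3,4-dihydro-2H-pyran | C[C@@](Cl)(/C=C/Br)[C@H]1COC(C)=CC1 | intermediate
22 | (5R)-3-bromo-5-[(2S,3E)-4-bromo-2-chlorobut-3-en-2-yl]-2-methyloxan-2-ol, C3 epimers | C[C@@](Cl)(/C=C/Br)[C@H]1COC(C)(O)C(Br)C1 | intermediate
23 | (2R,3S,5R)-3-bromo-5-[(2S,3E)-4-bromo-2-chlorobut-3-en-2-yl]-2-methyloxan-2-ol | C[C@@](Cl)(/C=C/Br)[C@H]1CO[C@@](C)(O)[C@@H](Br)C1 | target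

**Step count**
Total: 15 steps. Longest linear sequence: 13 steps (steps 1–4 and 7–15); the acid branch (steps 5 and 6) joins at step 7.

**Steps most likely to fail**

Step 8. The amide base may dehydrochlorinate the vinyl chloride, the [3,3] shift may be too slow at temperatures the silyl ketene acetal tolerates, the nascent tertiary allylic chloride may ionise, or leakage through a boat may erode the diastereoselectivity. The fallback sets out from 10 and returns at 18; it makes the C5–C(Cl) bond by enolate alkylation and brings in chlorine under cyclic stereocontrol.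
- Acylation of lithiated (R)-4-benzyl-1,3-oxazolidin-2-one with the pivaloyl mixed anhydride of 10 would give (4R)-4-benzyl-3-[4-(2-methyl-1,3-dioxolan-2-yl)butanoyl]-1,3-oxazolidin-2-one F1.
- Evans alkylation (NaN(SiMe3)2, tert-butyl bromoacetate, THF, −78 °C) on the enolate face away from the benzyl group would set the future C5 in tert-butyl (3S)-3-[(4R)-4-benzyl-2-oxo-1,3-oxazolidine-3-carbonyl]-5-(2-methyl-1,3-dioxolan-2-yl)pentanoate F2.
- LiBH4 would remove the auxiliary to give tert-butyl (3S)-3-(hydroxymethyl)-5-(2-methyl-1,3-dioxolan-2-yl)pentanoate F3, which should lactonise (PPTS, toluene, 80 °C) to (4S)-4-[2-(2-methyl-1,3-dioxolan-2-yl)ethyl]oxolan-2-one F4.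
- Enolate methylation (LiN(i-Pr)2, MeI, −78 °C) would give the trans lactone (3S,4S)-3-methyl-4-[2-(2-methyl-1,3-dioxolan-2-yl)ethyl]oxolan-2-one F5.
- A second enolisation followed by NCS should deliver chlorine anti to the C4 substituent, giving (3S,4R)-3-chloro-3-methyl-4-[2-(2-methyl-1,3-dioxolan-2-yl)ethyl]oxolan-2-one F6 with the relative configuration of the target.
- i-Bu2AlH at −78 °C would give the lactol (3S,4R)-3-chloro-3-methyl-4-[2-(2-methyl-1,3-dioxolan-2-yl)ethyl]oxolan-2-ol F7, whose open hydroxy aldehyde form would undergo Takai bromo-olefination (CrBr2, CHBr3, THF) to the (E)-bromoalkene 18. This last olefination, run on a lactol, is the least secure step of the fallback.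

Step 15. The thermodynamic bias between equatorial and axial bromine at C3 may be too small, so that the exchange stalls at a mixture, and bromine may drift to the methyl-side α-carbon. The fallback sets out from 21 and returns at 23, setting C3 kinetically.
- Br2 in CH2Cl2 at −78 °C would add to the enol ether to give (5R)-2,3-dibromo-5-[(2S,3E)-4-bromo-2-chlorobut-3-en-2-yl]-2-methyloxane F8.
- Et3N would eliminate HBr from it to give the bromo enol ether (3R)-5-bromo-3-[(2S,3E)-4-bromo-2-chlorobut-3-en-2-yl]-6-methyl-3,4-dihydro-2H-pyran F9.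
- Hydration with dilute aqueous HCl in THF at 0 °C should protonate C3 axially on the half-chair that keeps the side chain pseudo-equatorial, which places bromine equatorial, and water then adds axially at C2 to give 23.

Step 10. The alkene geometry may erode through a bridged bromonium ion and an anti addition/anti elimination course, or ipso attack may be sluggish because the adjacent C–Cl bond destabilises the β-silyl cation. The fallback sets out from 16 and returns at 17.
- Ozonolysis (O3, CH2Cl2, −78 °C; Me2S) would cleave the vinylsilane to methyl (2R,3S)-3-chloro-3-methyl-2-[2-(2-methyl-1,3-dioxolan-2-yl)ethyl]-4-oxobutanoate F10.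
- Takai bromo-olefination with divalent chromium (CrBr2, CHBr3, THF) would build the (E)-bromoalkene of 17 under the inherent E preference of that reaction.

**Further compounds**
F1 | step 8 | (4R)-4-benzyl-3-[4-(2-methyl-1,3-dioxolan-2-yl)butanoyl]-1,3-oxazolidin-2-one | CC1(CCCC(=O)N2[C@H](Cc3ccccc3)COC2=O)OCCO1
F2 | step 8 | tert-butyl (3S)-3-[(4R)-4-benzyl-2-oxo-1,3-oxazolidine-3-carbonyl]-5-(2-methyl-1,3-dioxolan-2-yl)pentanoate | CC1(CC[C@@H](CC(=O)OC(C)(C)C)C(=O)N2[C@H](Cc3ccccc3)COC2=O)OCCO1
F3 | step 8 | tert-butyl (3S)-3-(hydroxymethyl)-5-(2-methyl-1,3-dioxolan-2-yl)pentanoate | CC1(CC[C@@H](CC(=O)OC(C)(C)C)CO)OCCO1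
F4 | step 8 | (4S)-4-[2-(2-methyl-1,3-dioxolan-2-yl)ethyl]oxolan-2-one | CC1(CC[C@H]2CC(=O)OC2)OCCO1
F5 | step 8 | (3S,4S)-3-methyl-4-[2-(2-methyl-1,3-dioxolan-2-yl)ethyl]oxolan-2-one | C[C@H]1[C@H](CCC2(C)OCCO2)COC1=O
F6 | step 8 | (3S,4R)-3-chloro-3-methyl-4-[2-(2-methyl-1,3-dioxolan-2-yl)ethyl]oxolan-2-one | C[C@]1(Cl)[C@H](CCC2(C)OCCO2)COC1=O
F7 | step 8 | (3S,4R)-3-chloro-3-methyl-4-[2-(2-methyl-1,3-dioxolan-2-yl)ethyl]oxolan-2-ol (both anomers) | C[C@]1(Cl)[C@H](CCC2(C)OCCO2)COC1O
F8 | step 15 | (5R)-2,3-dibromo-5-[(2S,3E)-4-bromo-2-chlorobut-3-en-2-yl]-2-methyloxane (mixture at C2 and C3) | C[C@@](Cl)(/C=C/Br)[C@H]1COC(C)(Br)C(Br)C1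
F9 | step 15 | (3R)-5-bromo-3-[(2S,3E)-4-bromo-2-chlorobut-3-en-2-yl]-6-methyl-3,4-dihydro-2H-pyran | C[C@@](Cl)(/C=C/Br)[C@H]1COC(C)=C(Br)C1
F10 | step 10 | methyl (2R,3S)-3-chloro-3-methyl-2-[2-(2-methyl-1,3-dioxolan-2-yl)ethyl]-4-oxobutanoate | C[C@@](Cl)(C=O)[C@H](CCC1(C)OCCO1)C(=O)OC
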